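Atoms carry the locants of the target SMILES. Everything rests on cutting N36–C16 and C12–C15 together. C16 is the one carbon shared by the lactam (C16, C18, C19, C34, N36) and the 13-membered cyclophane ring, and it sits between N36 and the aryl-bound C15. A C15≡C16 alkyne can therefore be attacked by the amide nitrogen at C16 and arylated at C15 by C12 in one palladium-mediated aminoarylation that closes both rings. The precursor is the complete epoxy tricycle (rings A, B, C) carrying the 4-iodophenyl ether at C7 and, at C22, a C20 enol ether whose C19 bears a propargyl group and an N-sulfonyl carboxamide.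

Key step: step 19

Remarks on the chemistry
(a) Ring A = C2, C3, C4, C6, C31, C33; ring B = C6, C7, C30, C29, C31; ring C = C22, C23, C25, C27, C29, C30. β is the face of H6 and H29; α is the face of the C31 methyl, H30, O8 and the epoxide oxygen. Advanced intermediates are named with these locants.
(b) Assumption: the chiral lithium amide in step 1 shows the sense of induction established for 4-substituted cyclohexanones. If it is opposite, the enantiomeric amine is used.
(c) Design of the precursor: the amide nitrogen carries a 2-(trimethylsilyl)ethanesulfonyl (SES) group. It makes N–H acidic enough for carbonate, so the nitrogen reacts as a soft amidate, and it is removed by fluoride. The C20 enol is masked as its methoxymethyl (MOM) ether, which goes on oxygen selectively and is cleaved by the mild acid of the last step, sparing the epoxide.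
(d) (E)-3-Iodoacrylic acid, racemic (E)-pent-3-en-2-ol, 2-methylallylmagnesium chloride and 2-(trimethylsilyl)ethanesulfonamide are taken as purchasable.
(e) Coupling with enantiopure 14 in step 8 should turn any minor enantiomer carried from step 1 into a separable diastereomer.

Step 1
Reactants: 1 cis-3,5-dimethylcyclohexanone
Product: 2 (3S,5R)-3,5-dimethyl-1-(trimethylsilyloxy)cyclohex-1-ene
Conditions: (S,S)-[PhCH(CH3)]2NLi (from the amine and n-BuLi), Me3SiCl present from the start, THF, −78 °C
Reagents that add atoms: chlorotrimethylsilane, C[Si](C)(C)Cl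
Why: Enantiotopic-proton-selective deprotonation of the meso ketone by a chiral lithium amide with internal silyl quench (asymmetric desymmetrisation) decides which α-carbon becomes C6 and so fixes the absolute configuration at C2 and C4; no new stereocentre is created.

Step 2
Reactants: 2 (3S,5R)-3,5-dimethyl-1-(trimethylsilyloxy)cyclohex-1-ene; 3 trimethyl orthoformate
Product: 4 (3S,5R)-2-(dimethoxymethyl)-3,5-dimethylcyclohexan-1-one (both epimers at the acetal-bearing carbon)
Conditions: Me3SiOTf (10 mol%), CH2Cl2, −78 °C
Reagents that add atoms: none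
Why: Mukaiyama-type alkylation of the silyl enol ether by the dimethoxycarbenium ion is regiospecific for the future C6 and introduces C7; the configuration of the new centre is irrelevant because it becomes sp2 in step 3.

Step 3
Reactants: 4 (3S,5R)-2-(dimethoxymethyl)-3,5-dimethylcyclohexan-1-one; 5 2-methylallylmagnesium chloride
Product: 7 (4R,6S)-4,6-dimethyl-2-(2-methylallyl)cyclohex-1-ene-1-carbaldehyde, via tertiary alcohol 6 (not isolated)
Conditions: CH2=C(CH3)CH2MgCl, THF, −78 → 0 °C; then 1 M HCl, THF, rt
Reagents that add atoms: water, O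
Why: Grignard 1,2-addition of the allylic reagent to the ketone, followed by acid hydrolysis of the acetal and β-elimination of the tertiary hydroxyl, gives the conjugated tetrasubstituted enal (carbonyl transposition through a β-hydroxy aldehyde); no stereocentre is formed.

Step 4
Reactants: 7 (4R,6S)-4,6-dimethyl-2-(2-methylallyl)cyclohex-1-ene-1-carbaldehyde
Product: 9 (1R,2S,4R,6S)-2,4,6-trimethyl-2-(2-methylallyl)cyclohexane-1-carbaldehyde, via silyl enol ether 8 (not isolated)
Conditions: Me2CuLi (from CuI and MeLi), Me3SiCl, THF/Et2O, −78 → −40 °C; then 1 M HCl, THF, 0 °C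
Reagents that add atoms: lithium dimethylcuprate, [Li+].C[Cu-]C
Why: Chlorosilane-accelerated cuprate conjugate addition to the enal, in which methyl attacks C31 axially (antiparallel attack on the half-chair that keeps both ring methyls equatorial) and protonation of the silyl enol ether at C6 anti to the new axial methyl places the formyl group equatorial, which is also the more stable arrangement.

Step 5
Reactants: 9 (1R,2S,4R,6S)-2,4,6-trimethyl-2-(2-methylallyl)cyclohexane-1-carbaldehyde
Product: 10 (1R,2S,4R,6S)-2,4,6-trimethyl-2-(2-oxopropyl)cyclohexane-1-carbaldehyde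
Conditions: O3, CH2Cl2, −78 °C; then PPh3, −78 °C → rt
Reagents that add atoms: ozone, [O-][O+]=O
Why: Ozonolysis of the only C=C bond with reductive work-up unmasks the methyl ketone and leaves the aldehyde and all stereocentres untouched.

Step 6
Reactants: 11 racemic (E)-pent-3-en-2-ol
Product: 12 (S,E)-pent-3-en-2-ol
Conditions: Novozym 435 (immobilised Candida antarctica lipase B), vinyl acetate, hexane, rt, stopped just beyond half conversion
Reagents that add atoms: none
Why: Lipase-catalysed kinetic resolution by transesterification acylates the R enantiomer of secondary methyl carbinols preferentially, so the S alcohol should be recovered unchanged.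

Step 7
Reactants: 13 (E)-3-iodoacrylic acid; 12 (S,E)-pent-3-en-2-ol
Product: 14 (S,E)-pent-3-en-2-yl (E)-3-iodoacrylate
Conditions: DCC, DMAP (10 mol%), CH2Cl2, 0 °C → rt
Reagents that add atoms: none
Why: Steglich esterification proceeds with retention at the carbinol carbon and does not touch the vinyl iodide.

Step 8
Reactants: 10 (1R,2S,4R,6S)-2,4,6-trimethyl-2-(2-oxopropyl)cyclohexane-1-carbaldehyde; 14 (S,E)-pent-3-en-2-yl (E)-3-iodoacrylate
Product: 15 (S,E)-pent-3-en-2-yl (2E,4R)-4-hydroxy-4-[(1R,2S,4R,6S)-2,4,6-trimethyl-2-(2-oxopropyl)cyclohexyl]but-2-enoate (7R alcohol)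
Conditions: CrCl2 (4 equiv), NiCl2 (2 mol%), DMSO, rt
Reagents that add atoms: none
Why: Nozaki–Hiyama–Kishi addition of the alkenylchromium species is selective for the aldehyde over the ketone and the esters, and Felkin–Anh attack anti to the quaternary C31 should set the 7R carbinol.

Step 9
Reactants: 15 the 7R γ-hydroxy enoate; 16 4-iodophenol
Product: 17 (S,E)-pent-3-en-2-yl (2E,4S)-4-(4-iodophenoxy)-4-[(1R,2S,4R,6S)-2,4,6-trimethyl-2-(2-oxopropyl)cyclohexyl]but-2-enoate (7S aryl ether)
Conditions: PPh3, DIAD, toluene, 0 °C → rt
Reagents that add atoms: none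
Why: Mitsunobu etherification of the allylic alcohol with the acidic phenol goes by SN2 inversion and gives the 7S aryl ether of the target.

Step 10
Reactants: 17 the 7S aryl ether keto enoate
Product: 18 trans-hydrindane keto ester (ring B closed; C29 acetyl α and C30 CH2CO2-pentenyl chain β; 7S aryl ether)
Conditions: KOt-Bu (0.2 equiv), t-BuOH/THF (1:4), 0 °C
Reagents that add atoms: none
Why: Intramolecular Michael addition (5-exo-trig) of the more substituted ketone enolate to the enoate joins C29 to C30 across the two equatorial bonds of ring A (trans-hydrindane); attack occurs anti to the allylic aryloxy group with the allylic hydrogen in the alkene plane (sets C30), and the epimerisable C29 settles trans to the C30 chain.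

Step 11
Reactants: 18 trans-hydrindane keto ester
Product: 19 trans-hydrindane isopropenyl ester (C27=CH2 in place of the ketone)
Conditions: Ph3PCH3Br, KOt-Bu, THF, 0 °C → rt
Reagents that add atoms: methylenetriphenylphosphorane, C=P(c1ccccc1)(c1ccccc1)c1ccccc1
Why: Wittig methylenation of the methyl ketone; C29 is α to the carbonyl but already holds its thermodynamic configuration.

Step 12
Reactants: 19 trans-hydrindane isopropenyl ester
Product: 22 dienyl acid (22S,23R; C20 carboxylic acid at C22; C23 bearing methyl and an E-propenyl group), via silyl ketene acetal 20 (not isolated), via trimethylsilyl ester 21 (not isolated)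
Conditions: LiN(i-Pr)2 (1.2 equiv), Me3SiCl/Et3N, THF, −78 °C → rt, then 50 °C; 1 M HCl work-up
Reagents that add atoms: none
Why: Ireland–Claisen rearrangement, in which kinetic enolisation in THF puts C30 cis to the allylic oxygen and the chair transition state with the carbinol methyl equatorial transfers the S configuration of the ester to C23 (R) and sets C22 (S) anti to it.

Step 13
Reactants: 22 dienyl acid
Product: 23 tricyclic alkene acid (ring C closed with a C25=C27 double bond; C20 carboxylic acid at C22)
Conditions: RuCl2(=CHPh)(PCy3)(H2IMes) (second-generation Grubbs catalyst, 5 mol%), CH2Cl2, 40 °C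
Reagents that add atoms: none
Why: Ring-closing metathesis of the propenyl and isopropenyl groups forms the trisubstituted cyclohexene with loss of propene; the free acid is tolerated and the trans B/C fusion is already fixed by C29 and C30.

Step 14
Reactants: 23 tricyclic alkene acid
Product: 25 tricyclic epoxy acid (25,27-α-epoxide), via bromohydrin 24 (not isolated)
Conditions: NBS, THF/H2O (4:1), 0 °C; then K2CO3, MeOH, rt; work-up at pH 4
Reagents that add atoms: water, O
Why: Halohydrin route to the epoxide, in which the bromonium ion should form on the β face away from the axial C31 methyl, water opens it anti at the tertiary C27 (trans-diaxial) and intramolecular SN2 closure delivers the α-epoxide, the face a direct oxidant would not choose.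

Step 15
Reactants: 25 tricyclic epoxy acid; 26 Meldrum's acid
Product: 27 acyl Meldrum's acid (5-[hydroxy(tricyclyl)methylidene]-2,2-dimethyl-1,3-dioxane-4,6-dione)
Conditions: DCC, DMAP, CH2Cl2, 0 °C → rt
Reagents that add atoms: none
Why: C-Acylation of Meldrum's acid by the carbodiimide-activated acid under neutral conditions that the epoxide tolerates; this brings in C19 and C34.

Step 16
Reactants: 27 acyl Meldrum's acid; 28 2-(trimethylsilyl)ethanesulfonamide
Product: 30 N-SES β-keto amide (C20 ketone; C19 methylene; C34 N-sulfonyl carboxamide), via acylketene 29 (not isolated)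
Conditions: toluene, 100 °C
Reagents that add atoms: none
Why: Thermal cycloreversion of the acyl Meldrum's acid releases acetone and CO2, and the acylketene is trapped at nitrogen by the sulfonamide (acetoacetylation-type N–H addition).

Step 17
Reactants: 30 N-SES β-keto amide; 31 propargyl bromide
Product: 32 C19-propargyl N-SES β-keto amide (C19 epimers)
Conditions: NaH (2.1 equiv), THF/DMF (4:1), 0 °C; HC≡CCH2Br (1.0 equiv); AcOH quench
Reagents that add atoms: none
Why: Alkylation of the N,C-dianion of the β-keto acyl sulfonamide occurs at the more basic carbon C19 (β-dicarbonyl C-alkylation); the new centre is unselective and becomes sp2 in step 18.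

Step 18
Reactants: 32 C19-propargyl N-SES β-keto amide
Product: 33 key-step precursor (C20 MOM enol ether with C22 cis to C18; aryl iodide; terminal alkyne; N-SES carboxamide)
Conditions: KN(SiMe3)2 (2.05 equiv), THF, −78 °C; CH3OCH2Cl (1.0 equiv); AcOH quench
Reagents that add atoms: chloromethyl methyl ether, COCCl
Why: O-Alkylation of the enolate by the hard alkoxymethyl chloride (enol ether formation), in which potassium chelated between O20 and the amide oxygen holds the enolate U-shaped, so the ether oxygen ends cis to the carboxamide and C22 cis to C18.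

Step 19
Reactants: 33 key-step precursor
Product: 34 macrocyclic N-SES 5-arylidene lactam (arene cis to C18 across C15=C16; C20 MOM enol ether)
Conditions: Pd2(dba)3 (10 mol%), XPhos (25 mol%), Cs2CO3 (3 equiv), MeCN/toluene (1:1), 70 °C, syringe-pump addition to a final 1 mM
Reagents that add atoms: none
Why: Proposed new method: zerovalent palladium inserts into the C12–I bond, the arylpalladium iodide (divalent palladium) binds the terminal alkyne, the caesium sulfonyl amidate attacks C16 from the face opposite the metal, and C–C reductive elimination from the alkenyl(aryl)palladium species joins C15 to C12. The closest known reaction type is the intermolecular palladium-catalysed cyclisation–arylation of alkynoic acids and of alkynyl N-sulfonyl carbamates and amides with aryl halides, which gives arylidene heterocycles by the same anti addition; its use to close a strained cyclophane is untested. The lactam closes 5-exo-dig, and the 13-membered ring closes by reductive elimination from a 14-membered palladacycle, where the exergonic C–C bond formation should pay for bending the arene. No stereocentre is formed; anti aminopalladation fixes the C15=C16 geometry with the arene cis to C18, the only geometry the ring can hold. The step needs N- over O-attack, 5-exo over 6-endo closure, and ring closure over oligomerisation or alkyne C–H arylation: the fully deprotonated N-sulfonyl amide is a soft nitrogen nucleophile outside the coordination sphere, the terminal alkyne directs attack to C16, the enol ether blocks furan formation and holds C18 and C22 cis, and copper-free high dilution disfavours intermolecular coupling.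

Step 20
Reactants: 34 macrocyclic N-SES 5-arylidene lactam
Product: 35 macrocyclic N–H 5-arylidene lactam (C20 MOM enol ether)
Conditions: Bu4NF (3 equiv), THF, 0 °C → rt
Reagents that add atoms: none
Why: Fluoride-induced fragmentation of the 2-silylethylsulfonyl group (attack at silicon, β-elimination to ethene and SO2) frees the lactam nitrogen without touching the epoxide, the enol ether or the enamide.

Step 21
Reactants: 35 macrocyclic N–H 5-arylidene lactam
Product: 36 pyrrospirone O
Conditions: CF3CO2H (0.1 M), THF/H2O (4:1), 0 °C → rt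
Reagents that add atoms: water, O
Why: Mild acid hydrolysis cleaves the acetal-type enol ether to the hydrogen-bonded C20 enol and protonates the enamide at C15, and water adds to the cyclic N-acyliminium ion at C16; because this hydration is reversible, C16 should settle under thermodynamic control in the rigid cyclophane, with the hydroxyl expected on the open face (16S).

Compound list
1 | cis-3,5-dimethylcyclohexanone (meso) | C[C@H]1C[C@@H](C)CC(=O)C1 | starting material
2 | (3S,5R)-3,5-dimethyl-1-(trimethylsilyloxy)cyclohex-1-ene | C[C@@H]1C[C@H](C)C=C(O[Si](C)(C)C)C1 | intermediate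
3 | trimethyl orthoformate | COC(OC)OC | starting material
4 | (3S,5R)-2-(dimethoxymethyl)-3,5-dimethylcyclohexan-1-one, both epimers at ring C2 (future C6) | C[C@@H]1C[C@H](C)C(C(OC)OC)C(=O)C1 | intermediate
5 | 2-methylallylmagnesium chloride | C=C(C)C[Mg]Cl | starting material
6 | (3S,5R)-2-(dimethoxymethyl)-3,5-dimethyl-1-(2-methylallyl)cyclohexan-1-ol, diastereomer mixture at ring C1 and C2 | C[C@@H]1C[C@H](C)C(C(OC)OC)C(O)(CC(C)=C)C1 | intermediate (not isolated)
7 | (4R,6S)-4,6-dimethyl-2-(2-methylallyl)cyclohex-1-ene-1-carbaldehyde | C[C@@H]1C[C@H](C)C(C=O)=C(CC(C)=C)C1 | intermediate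
8 | (2S,4R,6S)-2,4,6-trimethyl-2-(2-methylallyl)-1-[(trimethylsilyloxy)methylidene]cyclohexane, E/Z mixture | C[C@@H]1C[C@H](C)C(=CO[Si](C)(C)C)[C@](C)(CC(C)=C)C1 | intermediate (not isolated)
9 | (1R,2S,4R,6S)-2,4,6-trimethyl-2-(2-methylallyl)cyclohexane-1-carbaldehyde | C[C@@H]1C[C@H](C)[C@@H](C=O)[C@](C)(CC(C)=C)C1 | intermediate
10 | (1R,2S,4R,6S)-2,4,6-trimethyl-2-(2-oxopropyl)cyclohexane-1-carbaldehyde | C[C@@H]1C[C@H](C)[C@@H](C=O)[C@](C)(CC(C)=O)C1 | intermediate
11 | racemic (E)-pent-3-en-2-ol | C/C=C/C(C)O | starting material
12 | (S,E)-pent-3-en-2-ol | C/C=C/[C@H](C)O | intermediate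
13 | (E)-3-iodoacrylic acid | OC(=O)/C=C/I | starting material
14 | (S,E)-pent-3-en-2-yl (E)-3-iodoacrylate | I/C=C/C(=O)O[C@@H](C)/C=C/C | intermediate
15 | (S,E)-pent-3-en-2-yl (2E,4R)-4-hydroxy-4-[(1R,2S,4R,6S)-2,4,6-trimethyl-2-(2-oxopropyl)cyclohexyl]but-2-enoate (7R alcohol) | C[C@@H]1C[C@H](C)[C@@H]([C@H](O)/C=C/C(=O)O[C@@H](C)/C=C/C)[C@](C)(CC(C)=O)C1 | intermediate
16 | 4-iodophenol | Oc1ccc(I)cc1 | starting material
17 | (S,E)-pent-3-en-2-yl (2E,4S)-4-(4-iodophenoxy)-4-[(1R,2S,4R,6S)-2,4,6-trimethyl-2-(2-oxopropyl)cyclohexyl]but-2-enoate (7S aryl ether) | C[C@@H]1C[C@H](C)[C@@H]([C@@H](Oc2ccc(I)cc2)/C=C/C(=O)O[C@@H](C)/C=C/C)[C@](C)(CC(C)=O)C1 | intermediate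
18 | trans-hydrindane keto ester: rings A and B, 7S 4-iodophenoxy group, C29 acetyl (α), C30 CH2CO2-[(S,E)-pent-3-en-2-yl] chain (β), C31 methyl (α), H6 and H29 β | C[C@@H]1C[C@H](C)[C@H]2[C@@H](Oc3ccc(I)cc3)[C@H](CC(=O)O[C@@H](C)/C=C/C)[C@@H](C(C)=O)[C@]2(C)C1 | intermediate
19 | trans-hydrindane isopropenyl ester: as 18 with C29 bearing isopropenyl (C27=CH2, C28 methyl) | C[C@@H]1C[C@H](C)[C@H]2[C@@H](Oc3ccc(I)cc3)[C@H](CC(=O)O[C@@H](C)/C=C/C)[C@@H](C(C)=C)[C@]2(C)C1 | intermediate
20 | trimethylsilyl ketene acetal of 19, C30 cis to the allylic oxygen | C[C@@H]1C[C@H](C)[C@H]2[C@@H](Oc3ccc(I)cc3)[C@H](/C=C(/O[Si](C)(C)C)O[C@@H](C)/C=C/C)[C@@H](C(C)=C)[C@]2(C)C1 | intermediate (not isolated)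
21 | trimethylsilyl ester of acid 22 | C[C@@H]1C[C@H](C)[C@H]2[C@@H](Oc3ccc(I)cc3)[C@H]([C@@H](C(=O)O[Si](C)(C)C)[C@H](C)/C=C/C)[C@@H](C(C)=C)[C@]2(C)C1 | intermediate (not isolated)
22 | dienyl acid: C30 bears (22S)-CH(CO2H)–(23R)-CH(CH3)–CH=CH–CH3 (E); C29 bears isopropenyl | C[C@@H]1C[C@H](C)[C@H]2[C@@H](Oc3ccc(I)cc3)[C@H]([C@@H](C(=O)O)[C@H](C)/C=C/C)[C@@H](C(C)=C)[C@]2(C)C1 | intermediate
23 | tricyclic alkene acid: rings A, B, C with C25=C27, 7S 4-iodophenoxy group and C20 carboxylic acid at C22, all centres as in the target | C[C@@H]1C[C@H](C)[C@H]2[C@@H](Oc3ccc(I)cc3)[C@@H]4[C@@H](C(=O)O)[C@H](C)C=C(C)[C@H]4[C@]2(C)C1 | intermediate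
24 | bromohydrin of 23: 25β-bromo, 27α-hydroxy | C[C@@H]1C[C@H](C)[C@H]2[C@@H](Oc3ccc(I)cc3)[C@@H]4[C@@H](C(=O)O)[C@H](C)[C@H](Br)[C@@](C)(O)[C@H]4[C@]2(C)C1 | intermediate (not isolated)
25 | tricyclic epoxy acid: 25,27-α-epoxide of 23 | C[C@@H]1C[C@H](C)[C@H]2[C@@H](Oc3ccc(I)cc3)[C@@H]4[C@@H](C(=O)O)[C@H](C)[C@H]5O[C@@]5(C)[C@H]4[C@]2(C)C1 | intermediate
26 | Meldrum's acid | CC1(C)OC(=O)CC(=O)O1 | starting material
27 | acyl Meldrum's acid of 25 (enol form) | C[C@@H]1C[C@H](C)[C@H]2[C@@H](Oc3ccc(I)cc3)[C@@H]4[C@@H](C(O)=C6C(=O)OC(C)(C)OC6=O)[C@H](C)[C@H]5O[C@@]5(C)[C@H]4[C@]2(C)C1 | intermediate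
28 | 2-(trimethylsilyl)ethanesulfonamide | C[Si](C)(C)CCS(N)(=O)=O | starting material
29 | acylketene from 27 (C20 ketone, C19=C34=O ketene) | C[C@@H]1C[C@H](C)[C@H]2[C@@H](Oc3ccc(I)cc3)[C@@H]4[C@@H](C(=O)C=C=O)[C@H](C)[C@H]5O[C@@]5(C)[C@H]4[C@]2(C)C1 | intermediate (not isolated)
30 | N-SES β-keto amide: C22–C20(=O)–C19H2–C34(=O)NH–SO2CH2CH2SiMe3 | C[C@@H]1C[C@H](C)[C@H]2[C@@H](Oc3ccc(I)cc3)[C@@H]4[C@@H](C(=O)CC(=O)NS(=O)(=O)CC[Si](C)(C)C)[C@H](C)[C@H]5O[C@@]5(C)[C@H]4[C@]2(C)C1 | intermediate
31 | propargyl bromide | C#CCBr | starting material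
32 | C19-propargyl N-SES β-keto amide, C19 epimers | C[C@@H]1C[C@H](C)[C@H]2[C@@H](Oc3ccc(I)cc3)[C@@H]4[C@@H](C(=O)C(CC#C)C(=O)NS(=O)(=O)CC[Si](C)(C)C)[C@H](C)[C@H]5O[C@@]5(C)[C@H]4[C@]2(C)C1 | intermediate
33 | key-step precursor: aryl iodide with propargyl C20 MOM enol ether (C22 cis to C18) and N-SES carboxamide | C[C@@H]1C[C@H](C)[C@H]2[C@@H](Oc5ccc(I)cc5)[C@@H]3[C@@H](/C(OCOC)=C(\CC#C)C(=O)NS(=O)(=O)CC[Si](C)(C)C)[C@H](C)[C@H]4O[C@@]4(C)[C@H]3[C@]2(C)C1 | intermediate
34 | key-step product: macrocyclic N-SES 5-arylidene lactam, arene cis to C18, C20 MOM enol ether | C[C@@H]1C[C@H](C)[C@H]2[C@H]3Oc4ccc(cc4)/C=C7\C/C(=C(/OCOC)[C@H]5[C@H](C)[C@H]6O[C@@]6(C)[C@H]([C@H]35)[C@]2(C)C1)C(=O)N7S(=O)(=O)CC[Si](C)(C)C | intermediate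
35 | macrocyclic N–H 5-arylidene lactam, C20 MOM enol ether | C[C@@H]1C[C@H](C)[C@H]2[C@H]3Oc4ccc(cc4)/C=C7\C/C(=C(/OCOC)[C@H]5[C@H](C)[C@H]6O[C@@]6(C)[C@H]([C@H]35)[C@]2(C)C1)C(=O)N7 | intermediate
36 | pyrrospirone O | C[C@@H]1C[C@H](C)[C@H]2[C@H]3Oc4ccc(cc4)C[C@]4(O)C/C(=C(/O)[C@H]5[C@H](C)[C@H]6O[C@@]6(C)[C@H]([C@H]35)[C@]2(C)C1)C(=O)N4 | target

Total step count: 21. Longest linear sequence: 19 steps (steps 1–5 and 8–21); steps 6 and 7 form the side branch to ester 14.

Steps most likely to fail

Step 19. Intermolecular coupling (aminoarylation between two molecules or arylation of the alkyne C–H) may outrun the strained ring closure. The amidate may also attack through oxygen, or add to the alkyne without arylation. The fallback sets out from 33 and uses two known reactions. Nitrogen is first added across the alkyne alone: a 5-exo-dig hydroamidation catalysed by PdCl2(MeCN)2 (divalent palladium) with Et3N in MeCN should give the N-SES 5-methylene lactam F1. The cyclophane is then closed by an intramolecular Heck reaction of the aryl iodide with the 1,1-disubstituted enamide double bond (Pd(OAc)2, P(o-tol)3, K2CO3, Bu4NCl, DMF, 80 °C, high dilution). The arene adds to the terminal carbon C15 and β-hydride elimination from C15 restores the C15=C16 bond, so the route is rejoined at 34.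

Step 10. Enolisation on the methyl side followed by Claisen-type condensation onto the ester, or γ-deprotonation of the aryloxy enoate with double-bond migration, may compete with the 5-exo addition. The fallback sets out from 17 and separates enolisation from C–C bond formation. Equilibrating silylation (Me3SiCl, NaI, Et3N, MeCN) should give the more substituted C29 trimethylsilyl enol ether F2. An intramolecular Mukaiyama–Michael reaction promoted by TiCl4 in CH2Cl2 at −78 °C then closes ring B without any basic species, and the route is rejoined at 18.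

Step 14. Facial selectivity may be poor or opposite to that expected, so that the bromonium ion forms on the α face and the β-epoxide results. The fallback sets out from 23 and replaces the two-stage halohydrin sequence by direct oxygen transfer from a peracid (3-chloroperbenzoic acid, NaHCO3, CH2Cl2, 0 °C). This puts oxygen on the face the electrophile attacks first, the opposite of what the halohydrin route delivers, so one of the two should give 25, where the route is rejoined. This fallback makes no compound outside the list (F0).

Further compounds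
F1 | step 19 | N-SES 5-methylene lactam (C15H2=C16 exocyclic; aryl iodide intact; C20 MOM enol ether) | C[C@@H]1C[C@H](C)[C@H]2[C@@H](Oc5ccc(I)cc5)[C@@H]3[C@@H](/C(OCOC)=C6\CC(=C)N(S(=O)(=O)CC[Si](C)(C)C)C6=O)[C@H](C)[C@H]4O[C@@]4(C)[C@H]3[C@]2(C)C1
F2 | step 10 | C29 trimethylsilyl enol ether of 17 (Z) | C[C@@H]1C[C@H](C)[C@@H]([C@@H](Oc2ccc(I)cc2)/C=C/C(=O)O[C@@H](C)/C=C/C)[C@](C)(/C=C(/C)O[Si](C)(C)C)C1
F0 | step 14 | none | none
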